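**Retrosynthetic overview**

- The strategy rests on ring A, the cyclopentane C1'–C5': C2' carries OH and CH3, C1' carries the CH2 arm and C5' carries isopropenyl. This is the formal anti-hydrate, across C1'–C2', of the cyclopentene carbaldehyde obtained from limonene by ring contraction.
- Disconnection 1: the C1'–CH2–C4 link to ring B is cut by reductive alkylation of the only C–H position of acyl trione 18 with hydroxy aldehyde 8.
- Disconnection 2: 8 comes from epoxy aldehyde 6 (C–O bond at the aldehyde α-carbon cleaved, α-carbon equilibrated), 6 from enal 5 by nucleophilic epoxidation anti to isopropenyl, and 5 from (R)-limonene.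
- Disconnection 3: ring B (18) comes from Dieckmann closure of triketo ester 17; its quaternary carbon is set by two Fráter–Seebach alkylations of ethyl (R)-3-hydroxybutanoate, and the acyl group comes from (S)-2-methylbutanoic acid.
- Ring order: ring A (step 4), temporary oxirane (closed in step 5, opened in step 6), ring B (step 13), union of the two halves (step 14).

Key step: step 5

Remark on the chemistry: 2 is carried as its cis/trans mixture because both oxirane carbons are cleaved in step 3; the enolised polycarbonyl compounds 16–20 are written as one tautomer (the central CH of 17 is enolised and is not a stereocentre); the descriptor of the isopropenyl-bearing carbon changes from S (5, 6) to R (7, 8, 20) only because CIP priorities change.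

**Route**

Step 1
Reactants: 1 (R)-(+)-limonene
Product: 2 (4R)-1-methyl-4-(prop-1-en-2-yl)-7-oxabicyclo[4.1.0]heptane (limonene 1,2-oxide; cis/trans mixture)
Conditions: mCPBA (1.0 equiv), NaHCO3, CH2Cl2, 0 °C
Reagents that add atoms: mCPBA, O=C(OO)c1cccc(Cl)c1
Why: Prilezhaev epoxidation, in which the peracid should attack the more electron-rich trisubstituted ring alkene well before the 1,1-disubstituted isopropenyl alkene; the diastereomer ratio does not matter.

Step 2
Reactants: 2 limonene 1,2-oxide
Product: 3 (1S,2S,4R)-p-menth-8-ene-1,2-diol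
Conditions: 1% aq. H2SO4, THF, 0 °C → rt
Reagents that add atoms: water, O
Why: Acid-catalysed epoxide hydrolysis with trans-diaxial opening (Fürst–Plattner rule) should converge both oxirane isomers on the trans-diol, and the isopropenyl group survives cold dilute acid.

Step 3
Reactants: 3 (1S,2S,4R)-p-menth-8-ene-1,2-diol
Product: 4 (3R)-6-oxo-3-(prop-1-en-2-yl)heptanal
Conditions: NaIO4, THF/H2O, 0 °C → rt
Reagents that add atoms: none
Why: Malaprade glycol cleavage opens the six-membered ring to the keto aldehyde, whose only stereocentre is not α to either carbonyl group and cannot epimerise.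

Step 4
Reactants: 4 (3R)-6-oxo-3-(prop-1-en-2-yl)heptanal
Product: 5 (5S)-2-methyl-5-(prop-1-en-2-yl)cyclopent-1-ene-1-carbaldehyde
Conditions: piperidine (0.1 equiv), AcOH (0.1 equiv), toluene, 80 °C
Reagents that add atoms: none
Why: Intramolecular aldol condensation in which the piperidine enamine of the aldehyde attacks the methyl ketone (5-enolexo) and the aldol dehydrates, closing ring A as the conjugated formyl cyclopentene while the non-acidic isopropenyl-bearing carbon keeps its configuration.

Step 5
Reactants: 5 (5S)-2-methyl-5-(prop-1-en-2-yl)cyclopent-1-ene-1-carbaldehyde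
Product: 6 (1S,2S,5R)-5-methyl-2-(prop-1-en-2-yl)-6-oxabicyclo[3.1.0]hexane-1-carbaldehyde
Conditions: 30% aq. H2O2 (3 equiv), NaOH (0.3 equiv), MeOH, −10 → 0 °C
Reagents that add atoms: hydrogen peroxide, OO
Why: Weitz–Scheffer nucleophilic epoxidation: hydroperoxide anion adds reversibly to the methyl-bearing β-carbon of the enal, and the enolate so formed attacks the proximal peroxide oxygen, expels hydroxide and forms the C–O bond at the aldehyde α-carbon. The closest known reaction type is the alkaline hydrogen peroxide epoxidation of cyclic enals and enones such as carvone, where a ring substituent steers the oxirane to the opposite face. The oxirane closes in a 3-exo-tet step. The two new stereocentres (C1 and C5 of the oxabicycle) are forced cis by the ring fusion, and their common face is decided in the closure step by the isopropenyl group on the carbon next to the α-carbon, which blocks its own face, so the oxirane should form trans to isopropenyl; since the conjugate addition is reversible, only the adduct that can close on the open face goes on. The step needs chemoselectivity for the electron-poor enal C=C over the isopropenyl alkene, which a nucleophilic oxidant secures, and conjugate over carbonyl addition, which low temperature and substoichiometric base should favour over Baeyer–Villiger-type loss of the formyl group.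

Step 6
Reactants: 6 (1S,2S,5R)-5-methyl-2-(prop-1-en-2-yl)-6-oxabicyclo[3.1.0]hexane-1-carbaldehyde
Product: 7 (2R,5R)-2-hydroxy-2-methyl-5-(prop-1-en-2-yl)cyclopentane-1-carbaldehyde (mixture of C1 epimers)
Conditions: SmI2 (2.2 equiv), THF/MeOH (3:1), −90 °C, 10 min; pH 7 phosphate buffer
Reagents that add atoms: none
Why: Reductive cleavage of a C–O bond α to a carbonyl group by divalent samarium: the ketyl formed by electron transfer to the aldehyde expels the oxirane oxygen from the α-carbon and MeOH protonates the resulting trivalent samarium enolate, so only the α C–O bond breaks, the carbinol carbon keeps the oxygen and configuration set in step 5, and at −90 °C fragmentation of the ketyl should outrun pinacol coupling.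

Step 7
Reactants: 7 (2R,5R)-2-hydroxy-2-methyl-5-(prop-1-en-2-yl)cyclopentane-1-carbaldehyde (mixture of C1 epimers)
Product: 8 (1S,2R,5R)-2-hydroxy-2-methyl-5-(prop-1-en-2-yl)cyclopentane-1-carbaldehyde
Conditions: DBU (0.2 equiv), toluene, 0 °C → rt
Reagents that add atoms: none
Why: Thermodynamic α-epimerisation of an aldehyde through its enolate, in which the formyl group should settle trans to both isopropenyl and methyl and cis to the hydroxyl; in an aprotic medium enolisation should be faster than E1cB loss of the poor tertiary hydroxide leaving group or retro-aldol opening, which needs the alkoxide.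

Step 8
Reactants: 9 ethyl (R)-3-hydroxybutanoate; 10 prenyl bromide
Product: 11 ethyl (2R,3R)-3-hydroxy-2-(3-methylbut-2-en-1-yl)butanoate
Conditions: LiN(iPr)2 (2.2 equiv), THF, −50 → −20 °C; then 10, −78 → 0 °C
Reagents that add atoms: none
Why: Fráter–Seebach alkylation, in which the lithium-chelated alkoxide enolate is attacked by the allylic bromide on the face opposite the C3 methyl group and should give the anti (2R,3R) ester.

Step 9
Reactants: 11 ethyl (2R,3R)-3-hydroxy-2-(3-methylbut-2-en-1-yl)butanoate
Product: 12 ethyl (2S,3R)-3-hydroxy-2-methyl-2-(3-methylbut-2-en-1-yl)butanoate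
Conditions: LiN(iPr)2 (2.3 equiv), THF, −40 → −10 °C; then MeI, DMPU, −78 → 0 °C
Reagents that add atoms: iodomethane, CI
Why: Second Fráter–Seebach alkylation, in which the chelated dianion again reacts on the face opposite the C3 methyl group, so methyl takes the position anti to the hydroxyl and prenyl the syn one, which sets the quaternary carbon as 2S (the order prenyl first, methyl second decides this configuration).

Step 10
Reactants: 12 ethyl (2S,3R)-3-hydroxy-2-methyl-2-(3-methylbut-2-en-1-yl)butanoate
Product: 13 ethyl (2S)-2-acetyl-2,5-dimethylhex-4-enoate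
Conditions: Dess–Martin periodinane, NaHCO3, CH2Cl2, 0 °C → rt
Reagents that add atoms: none
Why: Dess–Martin oxidation of the secondary alcohol to the methyl ketone leaves the prenyl alkene alone, and the quaternary α-carbon of the β-keto ester cannot enolise or racemise.

Step 11
Reactants: 13 ethyl (2S)-2-acetyl-2,5-dimethylhex-4-enoate; 14 (S)-2-methylbutanoic acid
Product: 16 ethyl (2S,6S)-2,6-dimethyl-2-(3-methylbut-2-en-1-yl)-3,5-dioxooctanoate, via acyl imidazole 15 (not isolated)
Conditions: 14, CDI, THF, rt; then added to 13, LiN(SiMe3)2 (3.1 equiv), THF, −78 → 0 °C; aq. NH4Cl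
Reagents that add atoms: none
Why: Claisen-type C-acylation of a kinetic lithium enolate by an acyl imidazole, in which only the acetyl methyl group of 13 can be deprotonated, the extra base takes up the imidazole N–H and the acidic diketone product, and the low temperature should keep the α-stereocentre of the acyl donor intact.

Step 12
Reactants: 16 ethyl (2S,6S)-2,6-dimethyl-2-(3-methylbut-2-en-1-yl)-3,5-dioxooctanoate
Product: 17 ethyl (2S,6S)-4-acetyl-2,6-dimethyl-2-(3-methylbut-2-en-1-yl)-3,5-dioxooctanoate
Conditions: MgCl2 (1.1 equiv), pyridine (2.2 equiv), AcCl (1.1 equiv), CH2Cl2, 0 °C → rt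
Reagents that add atoms: acetyl chloride, CC(=O)Cl
Why: Magnesium-chelate-mediated C-acylation of a 1,3-diketone, in which the magnesium diketonate should be acetylated at its central carbon to the triacylmethane, so that the acyl-bearing ring carbon is fixed on one flank of the quaternary carbon before ring B exists.

Step 13
Reactants: 17 ethyl (2S,6S)-4-acetyl-2,6-dimethyl-2-(3-methylbut-2-en-1-yl)-3,5-dioxooctanoate
Product: 18 (6R)-3,5-dihydroxy-6-methyl-2-[(2S)-2-methylbutanoyl]-6-(3-methylbut-2-en-1-yl)cyclohexa-2,4-dien-1-one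
Conditions: LiN(iPr)2 (3.2 equiv), THF, −78 → 0 °C; 1 M HCl
Reagents that add atoms: none
Why: Dieckmann condensation, in which kinetic deprotonation of the acetyl methyl group of the triacylmethane anion (favoured over the sec-butyl methine) gives a dianion whose terminal enolate closes ring B on the ethyl ester in a 6-exo-trig step; because the 2-methylbutanoyl group already sits on one flank, the two flanks of the quaternary carbon stay different and its configuration is carried into the ring.

Step 14
Reactants: 8 (1S,2R,5R)-2-hydroxy-2-methyl-5-(prop-1-en-2-yl)cyclopentane-1-carbaldehyde; 18 (6R)-3,5-dihydroxy-6-methyl-2-[(2S)-2-methylbutanoyl]-6-(3-methylbut-2-en-1-yl)cyclohexa-2,4-dien-1-one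
Product: 20 (6R)-3,5-dihydroxy-4-{[(1S,2R,5R)-2-hydroxy-2-methyl-5-(prop-1-en-2-yl)cyclopentyl]methyl}-6-methyl-2-[(2S)-2-methylbutanoyl]-6-(3-methylbut-2-en-1-yl)cyclohexa-2,4-dien-1-one, via alkylidene trione 19 (not isolated)
Conditions: Hantzsch ester (1.2 equiv), L-proline (10 mol%), CH2Cl2, rt
Reagents that add atoms: none
Why: Three-component reductive alkylation (Knoevenagel condensation followed by Hantzsch ester transfer hydrogenation), in which C4, the only C–H acidic position of 18, condenses with the aldehyde and hydride adds to the exocyclic carbon of 19, so the CH2 link forms without creating a stereocentre, and since 8 is already the thermodynamic epimer reversible enamine formation cannot erode it.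

**Compound list**

1 | (R)-(+)-limonene | CC1=CC[C@@H](CC1)C(C)=C | starting material
2 | (4R)-1-methyl-4-(prop-1-en-2-yl)-7-oxabicyclo[4.1.0]heptane, cis/trans mixture | CC12CC[C@H](CC1O2)C(C)=C | intermediate
3 | (1S,2S,4R)-p-menth-8-ene-1,2-diol | C[C@]1(O)CC[C@H](C[C@@H]1O)C(C)=C | intermediate
4 | (3R)-6-oxo-3-(prop-1-en-2-yl)heptanal | CC(=O)CC[C@H](CC=O)C(C)=C | intermediate
5 | (5S)-2-methyl-5-(prop-1-en-2-yl)cyclopent-1-ene-1-carbaldehyde | C=C(C)[C@@H]1CCC(C)=C1C=O | intermediate
6 | (1S,2S,5R)-5-methyl-2-(prop-1-en-2-yl)-6-oxabicyclo[3.1.0]hexane-1-carbaldehyde | C=C(C)[C@@H]1CC[C@@]2(C)O[C@@]12C=O | intermediate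
7 | (2R,5R)-2-hydroxy-2-methyl-5-(prop-1-en-2-yl)cyclopentane-1-carbaldehyde, mixture of C1 epimers | C=C(C)[C@@H]1CC[C@@](C)(O)C1C=O | intermediate
8 | (1S,2R,5R)-2-hydroxy-2-methyl-5-(prop-1-en-2-yl)cyclopentane-1-carbaldehyde | C=C(C)[C@@H]1CC[C@@](C)(O)[C@H]1C=O | intermediate
9 | ethyl (R)-3-hydroxybutanoate | CCOC(=O)C[C@@H](C)O | starting material
10 | prenyl bromide (1-bromo-3-methylbut-2-ene) | CC(C)=CCBr | starting material
11 | ethyl (2R,3R)-3-hydroxy-2-(3-methylbut-2-en-1-yl)butanoate | CCOC(=O)[C@H](CC=C(C)C)[C@@H](C)O | intermediate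
12 | ethyl (2S,3R)-3-hydroxy-2-methyl-2-(3-methylbut-2-en-1-yl)butanoate | CCOC(=O)[C@@](C)(CC=C(C)C)[C@@H](C)O | intermediate
13 | ethyl (2S)-2-acetyl-2,5-dimethylhex-4-enoate | CCOC(=O)[C@@](C)(CC=C(C)C)C(C)=O | intermediate
14 | (S)-2-methylbutanoic acid | CC[C@H](C)C(=O)O | starting material
15 | 1-[(2S)-2-methylbutanoyl]-1H-imidazole | CC[C@H](C)C(=O)n1ccnc1 | intermediate (not isolated)
16 | ethyl (2S,6S)-2,6-dimethyl-2-(3-methylbut-2-en-1-yl)-3,5-dioxooctanoate | CCOC(=O)[C@@](C)(CC=C(C)C)C(=O)CC(=O)[C@@H](C)CC | intermediate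
17 | ethyl (2S,6S)-4-acetyl-2,6-dimethyl-2-(3-methylbut-2-en-1-yl)-3,5-dioxooctanoate (triketo tautomer drawn) | CCOC(=O)[C@@](C)(CC=C(C)C)C(=O)C(C(C)=O)C(=O)[C@@H](C)CC | intermediate
18 | (6R)-3,5-dihydroxy-6-methyl-2-[(2S)-2-methylbutanoyl]-6-(3-methylbut-2-en-1-yl)cyclohexa-2,4-dien-1-one | C1=C(O)[C@@](C)(CC=C(C)C)C(=O)C(C(=O)[C@@H](C)CC)=C1O | intermediate
19 | (2R)-5-hydroxy-6-{[(1S,2R,5R)-2-hydroxy-2-methyl-5-(prop-1-en-2-yl)cyclopentyl]methylidene}-2-methyl-4-[(2S)-2-methylbutanoyl]-2-(3-methylbut-2-en-1-yl)cyclohex-4-ene-1,3-dione (alkene geometry open) | C=C(C)[C@@H]1CC[C@@](C)(O)[C@H]1C=C1C(=O)[C@@](C)(CC=C(C)C)C(=O)C(C(=O)[C@@H](C)CC)=C1O | intermediate (not isolated)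
20 | (6R)-3,5-dihydroxy-4-{[(1S,2R,5R)-2-hydroxy-2-methyl-5-(prop-1-en-2-yl)cyclopentyl]methyl}-6-methyl-2-[(2S)-2-methylbutanoyl]-6-(3-methylbut-2-en-1-yl)cyclohexa-2,4-dien-1-one (CNP0299585.2) | C=C(C)[C@@H]1CC[C@@](C)(O)[C@H]1CC1=C(O)[C@@](C)(CC=C(C)C)C(=O)C(C(=O)[C@@H](C)CC)=C1O | target

**Step count**

Total: 14 steps. Longest linear sequence: 8 steps (steps 1–7 and 14, from (R)-limonene). The ring B branch is 7 steps (steps 8–13 and 14).

**Steps most likely to fail, with fallbacks**

Step 5 (key step). Hydroperoxide may add to the formyl group instead of the fully substituted β-carbon, with Baeyer–Villiger-type loss of the one-carbon arm, or the ring closure may discriminate poorly between the two faces. The fallback moves the epoxidation to the alcohol oxidation level and puts the face under reagent control. It sets out from 5: Luche reduction (NaBH4, CeCl3·7H2O, MeOH, 0 °C) should give the allylic alcohol [(5S)-2-methyl-5-(prop-1-en-2-yl)cyclopent-1-en-1-yl]methanol F1. Sharpless asymmetric epoxidation (Ti(OiPr)4, D-(−)-diethyl tartrate, t-BuOOH, 4 Å molecular sieves, CH2Cl2, −20 °C) should then deliver oxygen to the face opposite isopropenyl, where tartrate control and substrate control are matched and the isolated isopropenyl alkene is inert, giving the epoxy alcohol [(1R,2S,5R)-5-methyl-2-(prop-1-en-2-yl)-6-oxabicyclo[3.1.0]hexan-1-yl]methanol F2. Dess–Martin oxidation of F2 comes back to the route at 6.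

Step 7. E1cB loss of the tertiary hydroxyl (back to 5) or retro-aldol ring opening may overtake α-epimerisation. The fallback sets the ring methine by stereospecific inversion instead of equilibration and builds ring B around the arm, so that neither the aldol aldehyde nor the coupling of step 14 is needed. It sets out from 6 and comes back to the route at 20, using 13 and 15 on the way.
- Wittig olefination of 6 with methyl (triphenylphosphoranylidene)acetate (toluene, 80 °C) should give the alkenyl oxirane methyl (2E)-3-[(1S,2S,5R)-5-methyl-2-(prop-1-en-2-yl)-6-oxabicyclo[3.1.0]hexan-1-yl]prop-2-enoate F3.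
- Palladium-catalysed formate hydrogenolysis of the alkenyl oxirane (Pd2(dba)3·CHCl3, n-Bu3P, HCO2H, Et3N, dioxane, rt) should follow: zerovalent palladium ionises the allylic C–O bond from the face opposite oxygen and hydride is passed from the metal to the ring carbon, so that carbon is inverted. This should give methyl (2E)-3-[(1S,2R,5R)-2-hydroxy-2-methyl-5-(prop-1-en-2-yl)cyclopentyl]prop-2-enoate F4, with the side chain trans to isopropenyl and cis to the hydroxyl.
- Conjugate reduction with Mg in MeOH should give the saturated ester methyl 3-[(1S,2R,5R)-2-hydroxy-2-methyl-5-(prop-1-en-2-yl)cyclopentyl]propanoate F5, which on warming with pyridinium p-toluenesulfonate in benzene should close to the lactone (4aS,5R,7aR)-7a-methyl-5-(prop-1-en-2-yl)hexahydrocyclopenta[b]pyran-2(3H)-one F6.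
- The lithium enolate of 13 (two equivalents, LiN(SiMe3)2, THF, −78 → 0 °C) should open the lactone in a Claisen-type acylation to the hydroxy diketo ester ethyl (2S)-7-[(1S,2R,5R)-2-hydroxy-2-methyl-5-(prop-1-en-2-yl)cyclopentyl]-2-methyl-2-(3-methylbut-2-en-1-yl)-3,5-dioxoheptanoate F7.
- C-acylation of its magnesium diketonate with 15 (MgCl2, Et3N, MeCN) should give the triketo ester ethyl (2S)-7-[(1S,2R,5R)-2-hydroxy-2-methyl-5-(prop-1-en-2-yl)cyclopentyl]-2-methyl-2-(3-methylbut-2-en-1-yl)-4-[(2S)-2-methylbutanoyl]-3,5-dioxoheptanoate F8.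
- Dieckmann closure of F8 (LiN(iPr)2, 4.2 equiv, THF, −78 → 0 °C; dilute HCl), with the C6 enolate attacking the ester, should give 20.

Step 14. The secondary amine may dehydrate or cleave the aldol aldehyde through its enamine before the hindered formyl group condenses, or alkylidene 19 may be captured by a second molecule of 18 or by the neighbouring hydroxyl before hydride transfer. The fallback takes the hydroxyl out of play for the union and frees it afterwards. It sets out from 8: silylation (Et3SiOTf, 2,6-lutidine, CH2Cl2, −78 °C) should give (1S,2R,5R)-2-methyl-5-(prop-1-en-2-yl)-2-[(triethylsilyl)oxy]cyclopentane-1-carbaldehyde F9. The same reductive alkylation with 18 (Hantzsch ester, L-proline, CH2Cl2, rt) should pass through the silylated alkylidene trione F10 to the triethylsilyl ether of the target F11. HF·pyridine (THF, 0 °C) then comes back to the route at 20.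

**Further compounds**

F1 | step 5 | [(5S)-2-methyl-5-(prop-1-en-2-yl)cyclopent-1-en-1-yl]methanol | C=C(C)[C@@H]1CCC(C)=C1CO
F2 | step 5 | [(1R,2S,5R)-5-methyl-2-(prop-1-en-2-yl)-6-oxabicyclo[3.1.0]hexan-1-yl]methanol | C=C(C)[C@@H]1CC[C@@]2(C)O[C@@]12CO
F3 | step 7 | methyl (2E)-3-[(1S,2S,5R)-5-methyl-2-(prop-1-en-2-yl)-6-oxabicyclo[3.1.0]hexan-1-yl]prop-2-enoate | C=C(C)[C@@H]1CC[C@@]2(C)O[C@@]12/C=C/C(=O)OC
F4 | step 7 | methyl (2E)-3-[(1S,2R,5R)-2-hydroxy-2-methyl-5-(prop-1-en-2-yl)cyclopentyl]prop-2-enoate | C=C(C)[C@@H]1CC[C@@](C)(O)[C@H]1/C=C/C(=O)OC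
F5 | step 7 | methyl 3-[(1S,2R,5R)-2-hydroxy-2-methyl-5-(prop-1-en-2-yl)cyclopentyl]propanoate | C=C(C)[C@@H]1CC[C@@](C)(O)[C@H]1CCC(=O)OC
F6 | step 7 | (4aS,5R,7aR)-7a-methyl-5-(prop-1-en-2-yl)hexahydrocyclopenta[b]pyran-2(3H)-one | C=C(C)[C@@H]1CC[C@@]2(C)OC(=O)CC[C@@H]12
F7 | step 7 | ethyl (2S)-7-[(1S,2R,5R)-2-hydroxy-2-methyl-5-(prop-1-en-2-yl)cyclopentyl]-2-methyl-2-(3-methylbut-2-en-1-yl)-3,5-dioxoheptanoate | C=C(C)[C@@H]1CC[C@@](C)(O)[C@H]1CCC(=O)CC(=O)[C@](C)(CC=C(C)C)C(=O)OCC
F8 | step 7 | ethyl (2S)-7-[(1S,2R,5R)-2-hydroxy-2-methyl-5-(prop-1-en-2-yl)cyclopentyl]-2-methyl-2-(3-methylbut-2-en-1-yl)-4-[(2S)-2-methylbutanoyl]-3,5-dioxoheptanoate (triketo tautomer drawn) | C=C(C)[C@@H]1CC[C@@](C)(O)[C@H]1CCC(=O)C(C(=O)[C@@H](C)CC)C(=O)[C@](C)(CC=C(C)C)C(=O)OCC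
F9 | step 14 | (1S,2R,5R)-2-methyl-5-(prop-1-en-2-yl)-2-[(triethylsilyl)oxy]cyclopentane-1-carbaldehyde | C=C(C)[C@@H]1CC[C@@](C)(O[Si](CC)(CC)CC)[C@H]1C=O
F10 | step 14 | triethylsilyl ether of alkylidene trione 19 (alkene geometry open) | C=C(C)[C@@H]1CC[C@@](C)(O[Si](CC)(CC)CC)[C@H]1C=C1C(=O)[C@@](C)(CC=C(C)C)C(=O)C(C(=O)[C@@H](C)CC)=C1O
F11 | step 14 | triethylsilyl ether of 20 at the tertiary hydroxyl | C=C(C)[C@@H]1CC[C@@](C)(O[Si](CC)(CC)CC)[C@H]1CC1=C(O)[C@@](C)(CC=C(C)C)C(=O)C(C(=O)[C@@H](C)CC)=C1O
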